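Numbering (spiro[5.5]undecane): ring A = C1(Me)=C2H–C3H(OH)–C4H(Br)–C5Me2, spiro atom C6, ring B = C7H2–C8(Br)=C9(Me)–C10H2–C11H2.
Retrosynthesis: C3–O and C4–Br are taken back to the ring A enone; the C8(Br)=C9(Me) unit of ring B is taken back to a C9 ketone and then to a spiro-fused cyclohexa-2,5-dienone; finally the ring A bonds C2–C3 and C1–C6 are cut together, which releases C1(Me)=C2H as propyne and leaves 3-(4-methoxyphenyl)-3-methylbutanoyl chloride.
Enabling feature: at the ketone level ring A is a 3-methylcyclohex-2-enone whose C1=C2 unit lies between acyl carbon C3 and spiro atom C6, and in ring B C9 is para to C6, so ring B is a masked 4-methoxyphenyl ring with C6 as its ipso carbon and C5 as its benzylic gem-dimethyl carbon.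
Forward: the arene (future ring B) is alkylated first; ring A closes in one acylation/ipso-spirocyclization cascade that dearomatizes ring B; ring B is desymmetrized and converted into the bromoalkene; ring A is brominated and reduced last.
Stereochemistry: C6 from a ligand-controlled copper hydride desymmetrization of the prochiral dienone; C4 from C6 by equilibration of the α-bromo ketone; C3 from C4 and C5 by substrate-controlled reduction followed by Mitsunobu inversion.

Key step: step 3

Assumption: in step 4 the ligand antipode is chosen so that the catalyst reduces the enone arm destined to become C7–C8.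

Step 1
Reactants: 1 anisole; 2 3-methylbut-2-enoic acid
Product: 3 3-(4-methoxyphenyl)-3-methylbutanoic acid
Conditions: AlCl3, CH2Cl2, 0 °C to rt
Reagents that add atoms: none
Why: Friedel–Crafts alkylation in which the AlCl3-activated enoic acid reacts as a tertiary cation equivalent and alkylates anisole para to the methoxy group, which joins the future C5 gem-dimethyl carbon to the future spiro carbon C6.

Step 2
Reactants: 3 3-(4-methoxyphenyl)-3-methylbutanoic acid
Product: 4 3-(4-methoxyphenyl)-3-methylbutanoyl chloride
Conditions: (COCl)2, DMF (cat.), CH2Cl2, 0 °C to rt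
Reagents that add atoms: oxalyl chloride, ClC(=O)C(=O)Cl
Why: Standard acid chloride formation through DMF-catalysed (Vilsmeier-type) activation, to which the aryl methyl ether is inert.

Step 3
Reactants: 4 3-(4-methoxyphenyl)-3-methylbutanoyl chloride; 5 propyne
Product: 7 1,5,5-trimethylspiro[5.5]undeca-1,7,10-triene-3,9-dione, via oxocarbenium tetrachloroaluminate 6 (not isolated)
Conditions: AlCl3 (2.5 equiv), propyne (5 equiv), CH2Cl2, −78 to −20 °C; aq NaHCO3
Reagents that add atoms: none
Why: Proposed new method: AlCl3 ionizes 4 to the acylium ion, which acylates propyne at its terminal carbon (new C2–C3 bond) to give the methyl-stabilized vinyl cation at C1, and the 4-methoxyphenyl ring then attacks C1 through its ipso carbon (new C1–C6 bond) to give oxocarbenium ion 6, which chloride demethylates to the dienone. The closest known reaction types are the AlCl3-mediated acylation of alkynes and the electrophile-induced ipso-cyclization of 4-methoxyphenyl-tethered alkynes and ynones to spirocyclohexadienones; their merger in one flask at this tether length is the untested part. Ring A closes in a 6-endo-dig mode with respect to the alkyne-derived cation, as an ipso (spiro) Friedel–Crafts alkylation, while ring B is not closed but dearomatized. No stereocenter is formed, because C6 carries two identical enone arms in 7 and stays prochiral until step 4, and the C1=C2 geometry is fixed by the ring. The step needs Markovnikov acylation (secured by the methyl group, which stabilizes the cation at C1) and ipso attack para to the methoxy group in preference to ortho attack (a seven-membered ring) and to self-acylation of 4 at a position meta to the methoxy group, which the para donor, the tether length, excess propyne and low temperature should secure.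

Step 4
Reactants: 7 1,5,5-trimethylspiro[5.5]undeca-1,7,10-triene-3,9-dione
Product: 9 (6S)-8-bromo-1,5,5-trimethylspiro[5.5]undeca-1,10-diene-3,9-dione, via silyl dienol ether 8 (not isolated)
Conditions: Cu(OAc)2 (5 mol %), DTBM-SEGPHOS (5.5 mol %, the antipode that leads to the 6S product), PhMe2SiH (1.1 equiv), toluene, −40 °C; then NBS, THF, −78 °C
Reagents that add atoms: N-bromosuccinimide, O=C1CCC(=O)N1Br
Why: Copper hydride conjugate reduction that desymmetrizes the prochiral cyclohexa-2,5-dienone, in which hydride goes to C7 of one enantiotopic enone arm on the ring B face anti to the C5 gem-dimethyl carbon, the chiral bisphosphine chooses the arm and thereby the C6 configuration, the β,β-disubstituted ring A enone reacts more slowly, and NBS brominates silyl dienol ether 8 regiospecifically at C8 (whose configuration is irrelevant, since C8 becomes sp2 in step 6).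

Step 5
Reactants: 9 (6S)-8-bromo-1,5,5-trimethylspiro[5.5]undeca-1,10-diene-3,9-dione
Product: 10 (6S)-8-bromo-9-hydroxy-1,5,5,9-tetramethylspiro[5.5]undeca-1,10-dien-3-one
Conditions: MeLi, CeCl3, THF, −78 °C; aq NH4Cl
Reagents that add atoms: methyllithium, [Li]C
Why: Chemoselective 1,2-addition of the weakly basic organocerium reagent to the ring B carbonyl, which is activated by the α-bromine and unhindered, whereas the ring A carbonyl belongs to a β,β-disubstituted enone shielded by the axial C5 methyl group; the new C9 center forms as a mixture that is erased in step 6.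

Step 6
Reactants: 10 (6S)-8-bromo-9-hydroxy-1,5,5,9-tetramethylspiro[5.5]undeca-1,10-dien-3-one
Product: 11 (6S)-8-bromo-1,5,5,9-tetramethylspiro[5.5]undeca-1,8,10-trien-3-one
Conditions: TsOH·H2O (5 mol %), benzene, 50 °C
Reagents that add atoms: none
Why: Acid-catalysed E1 dehydration of the tertiary allylic alcohol, in which loss of the bromine-acidified C8 proton from the allyl cation gives the fully conjugated diene with the tetrasubstituted C8(Br)=C9(Me) bond as the thermodynamic product, so that all C8/C9 diastereomers of 10 converge.

Step 7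
Reactants: 11 (6S)-8-bromo-1,5,5,9-tetramethylspiro[5.5]undeca-1,8,10-trien-3-one
Product: 12 (6R)-8-bromo-1,5,5,9-tetramethylspiro[5.5]undeca-1,8-dien-3-one
Conditions: KO2CN=NCO2K, AcOH, MeOH/CH2Cl2, 0 °C to rt
Reagents that add atoms: none
Why: Diimide reduction (concerted syn transfer of two hydrogens) should select the cis-disubstituted C10=C11 bond over the tetrasubstituted bromoalkene and the trisubstituted enone alkene and leaves the C–Br bond and the ketone untouched; the C6 descriptor changes only through the priority rules.

Step 8
Reactants: 12 (6R)-8-bromo-1,5,5,9-tetramethylspiro[5.5]undeca-1,8-dien-3-one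
Product: 15 (4S,6S)-4,8-dibromo-1,5,5,9-tetramethylspiro[5.5]undeca-1,8-dien-3-one, via trimethylsilyl dienol ether 13 (not isolated), via (4R)-bromo ketone 14 (not isolated)
Conditions: LiN(SiMe3)2, Me3SiCl, THF, −78 °C; NBS, THF, −78 to 0 °C; DBU (0.1 equiv), CH2Cl2, rt
Reagents that add atoms: N-bromosuccinimide, O=C1CCC(=O)N1Br
Why: Kinetic α'-deprotonation of the enone at C4, silylation and electrophilic bromination of dienol ether 13 place bromine at C4, and base-mediated epimerization through the enolate (no β-hydrogen is available for elimination) should funnel 14 into 15, in which bromine is equatorial in the favoured ring A half-chair (C11 pseudoaxial, the C1 methyl group tilted over sp2 C8 and away from the axial C10 hydrogen) and therefore cis to C7.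

Step 9
Reactants: 15 (4S,6S)-4,8-dibromo-1,5,5,9-tetramethylspiro[5.5]undeca-1,8-dien-3-one
Product: 16 (3R,4S,6S)-4,8-dibromo-1,5,5,9-tetramethylspiro[5.5]undeca-1,8-dien-3-ol
Conditions: iBu2AlH, CH2Cl2, −78 °C
Reagents that add atoms: none
Why: 1,2-Reduction of the enone by a bulky aluminium hydride, in which the axial C5 methyl group blocks axial attack at C3, so that hydride should arrive on the equatorial trajectory and give the axial (3R) alcohol cis to the equatorial C4 bromine.

Step 10
Reactants: 16 (3R,4S,6S)-4,8-dibromo-1,5,5,9-tetramethylspiro[5.5]undeca-1,8-dien-3-ol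
Product: 17 (3S,4S,6S)-4,8-dibromo-1,5,5,9-tetramethylspiro[5.5]undeca-1,8-dien-3-yl 2-chloroacetate
Conditions: ClCH2CO2H, PPh3, iPrO2CN=NCO2iPr, THF, 0 °C to rt
Reagents that add atoms: chloroacetic acid, OC(=O)CCl
Why: Mitsunobu reaction in which chloroacetate displaces the activated pseudoaxial allylic C3–O bond with inversion to give the equatorial (3S) ester trans to bromine.

Step 11
Reactants: 17 (3S,4S,6S)-4,8-dibromo-1,5,5,9-tetramethylspiro[5.5]undeca-1,8-dien-3-yl 2-chloroacetate
Product: 18 (3S,4S,6S)-4,8-dibromo-1,5,5,9-tetramethylspiro[5.5]undeca-1,8-dien-3-ol (CNP0268938.1)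
Conditions: K2CO3, MeOH, 0 °C
Reagents that add atoms: none
Why: Mild base-catalysed transesterification of the activated chloroacetate frees the alcohol without touching either bromide, epoxide closure being slow because the diequatorial bromohydrin would have to reach a strained diaxial conformer.

Compound list
1 | anisole | COc1ccccc1 | starting material
2 | 3-methylbut-2-enoic acid | CC(C)=CC(=O)O | starting material
3 | 3-(4-methoxyphenyl)-3-methylbutanoic acid | COc1ccc(cc1)C(C)(C)CC(=O)O | intermediate
4 | 3-(4-methoxyphenyl)-3-methylbutanoyl chloride | COc1ccc(cc1)C(C)(C)CC(=O)Cl | intermediate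
5 | propyne | CC#C | starting material
6 | methyl(1,5,5-trimethyl-3-oxospiro[5.5]undeca-1,7,10-trien-9-ylidene)oxonium tetrachloroaluminate | CC1=CC(=O)CC(C)(C)C12C=CC(=[O+]C)C=C2.Cl[Al-](Cl)(Cl)Cl | intermediate
7 | 1,5,5-trimethylspiro[5.5]undeca-1,7,10-triene-3,9-dione | CC1=CC(=O)CC(C)(C)C12C=CC(=O)C=C2 | intermediate
8 | (6S)-9-[dimethyl(phenyl)silyl]oxy-1,5,5-trimethylspiro[5.5]undeca-1,8,10-trien-3-one | CC1=CC(=O)CC(C)(C)[C@]12C=CC(O[Si](C)(C)c3ccccc3)=CC2 | intermediate
9 | (6S)-8-bromo-1,5,5-trimethylspiro[5.5]undeca-1,10-diene-3,9-dione (both C8 epimers) | CC1=CC(=O)CC(C)(C)[C@]12C=CC(=O)C(Br)C2 | intermediate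
10 | (6S)-8-bromo-9-hydroxy-1,5,5,9-tetramethylspiro[5.5]undeca-1,10-dien-3-one (mixture at C8 and C9) | CC1=CC(=O)CC(C)(C)[C@]12C=CC(C)(O)C(Br)C2 | intermediate
11 | (6S)-8-bromo-1,5,5,9-tetramethylspiro[5.5]undeca-1,8,10-trien-3-one | CC1=CC(=O)CC(C)(C)[C@]12C=CC(C)=C(Br)C2 | intermediate
12 | (6R)-8-bromo-1,5,5,9-tetramethylspiro[5.5]undeca-1,8-dien-3-one | CC1=CC(=O)CC(C)(C)[C@]12CCC(C)=C(Br)C2 | intermediate
13 | (6S)-8-bromo-1,5,5,9-tetramethyl-3-(trimethylsilyloxy)spiro[5.5]undeca-1,3,8-triene | CC1=CC(O[Si](C)(C)C)=CC(C)(C)[C@]12CCC(C)=C(Br)C2 | intermediate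
14 | (4R,6S)-4,8-dibromo-1,5,5,9-tetramethylspiro[5.5]undeca-1,8-dien-3-one | CC1=CC(=O)[C@H](Br)C(C)(C)[C@]12CCC(C)=C(Br)C2 | intermediate
15 | (4S,6S)-4,8-dibromo-1,5,5,9-tetramethylspiro[5.5]undeca-1,8-dien-3-one | CC1=CC(=O)[C@@H](Br)C(C)(C)[C@]12CCC(C)=C(Br)C2 | intermediate
16 | (3R,4S,6S)-4,8-dibromo-1,5,5,9-tetramethylspiro[5.5]undeca-1,8-dien-3-ol (OH cis to Br) | CC1=C[C@@H](O)[C@@H](Br)C(C)(C)[C@]12CCC(C)=C(Br)C2 | intermediate
17 | (3S,4S,6S)-4,8-dibromo-1,5,5,9-tetramethylspiro[5.5]undeca-1,8-dien-3-yl 2-chloroacetate | CC1=C[C@H](OC(=O)CCl)[C@@H](Br)C(C)(C)[C@]12CCC(C)=C(Br)C2 | intermediate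
18 | (3S,4S,6S)-4,8-dibromo-1,5,5,9-tetramethylspiro[5.5]undeca-1,8-dien-3-ol (OH trans to Br) | CC1=C[C@H](O)[C@@H](Br)C(C)(C)[C@]12CCC(C)=C(Br)C2 | target

Total step count: 11 steps. Longest linear sequence: 11 steps (fully linear from anisole).

Steps most likely to fail

Step 3 (the step that carries the label). The acylium ion may acylate its own arene ring faster than it is trapped by propyne, the vinyl cation may be quenched without cyclizing, or the dienone may undergo an acid-induced 1,2-shift with rearomatization. The fallback uses known chemistry and sets out from 4. Amidation with MeNHOMe·HCl and pyridine gives the Weinreb amide N-methoxy-3-(4-methoxyphenyl)-N,3-dimethylbutanamide F1. Addition of MeC≡CMgBr gives the ynone 6-(4-methoxyphenyl)-6-methylhept-2-yn-4-one F2. A dearomatizing ipso-spirocyclization of this anisole-tethered ynone, catalysed by AgOTf or Cu(OTf)2 (or promoted by TfOH) in wet CH2Cl2, is a known reaction class; it closes C1–C6 and comes back to the route at 7.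

Step 4. Discrimination between the two enantiotopic enone arms may be poor, because hydride transfer to the neopentyl-type β-carbons is slow and the facial bias from C5 is not absolute; conjugate reduction of the ring A enone or 1,2-reduction may also compete. The fallback sets out from 7 and replaces the metal hydride by biocatalysis. An ene-reductase of the Old Yellow Enzyme family (NADPH recycled with glucose dehydrogenase), a known way to reduce one alkene of 4,4-disubstituted cyclohexa-2,5-dienones, should give (6S)-1,5,5-trimethylspiro[5.5]undeca-1,10-diene-3,9-dione F3. Kinetic enolization at the accessible C8 methylene with LiN(SiMe3)2 and Me3SiCl (the neopentyl C4 methylene of ring A is far more hindered) gives (6S)-1,5,5-trimethyl-9-(trimethylsilyloxy)spiro[5.5]undeca-1,8,10-trien-3-one F4, and NBS comes back to the route at 9.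

Step 8. The equilibrium between the C4 epimers may not lie far enough on the side of 15, since the bias rests on a small conformational preference of ring A, and base may cause loss or migration of bromine. The fallback sets out from the kinetic mixture of 14 and 15, with DBU omitted, and moves the stereochemical sorting to the alcohol stage. The mixture is reduced with iBu2AlH as in step 9, and 16 is separated by chromatography from its diastereomer (3S,4R,6S)-4,8-dibromo-1,5,5,9-tetramethylspiro[5.5]undeca-1,8-dien-3-ol F5. The sequence comes back to the route at 16. F5 is oxidized with the periodinane 1,1,1-triacetoxy-1,2-benziodoxol-3-one back to ketone 14 for another epimerization and reduction cycle.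

Further compounds
F1 | step 3 | N-methoxy-3-(4-methoxyphenyl)-N,3-dimethylbutanamide | CON(C)C(=O)CC(C)(C)c1ccc(OC)cc1
F2 | step 3 | 6-(4-methoxyphenyl)-6-methylhept-2-yn-4-one | CC#CC(=O)CC(C)(C)c1ccc(OC)cc1
F3 | step 4 | (6S)-1,5,5-trimethylspiro[5.5]undeca-1,10-diene-3,9-dione | CC1=CC(=O)CC(C)(C)[C@]12C=CC(=O)CC2
F4 | step 4 | (6S)-1,5,5-trimethyl-9-(trimethylsilyloxy)spiro[5.5]undeca-1,8,10-trien-3-one | CC1=CC(=O)CC(C)(C)[C@]12C=CC(O[Si](C)(C)C)=CC2
F5 | step 8 | (3S,4R,6S)-4,8-dibromo-1,5,5,9-tetramethylspiro[5.5]undeca-1,8-dien-3-ol | CC1=C[C@H](O)[C@H](Br)C(C)(C)[C@]12CCC(C)=C(Br)C2
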